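(The runs come from a simulation on assumed constants, and the scatter is random.)

Prd is what this flask makes, and Sub + Rgt -> Prd spends one Sub for each Prd, so I follow Prd through the logarithm of Sub. Flask eta has the charge of gamma and is asked about at a later time.

| setting | gamma | delta | beta | epsilon | eta |
|---|---|---|---|---|---|
| Sub | 0.500 M | 0.750 M | 0.500 M | 0.500 M | 0.500 M |
| Rgt | 0.550 M | 0.550 M | 0.550 M | 1.10 M | 0.550 M |
| Cat | 0.0500 M | 0.0500 M | 0.150 M | 0.0500 M | 0.0500 M |
| time |  |  |  |  | 70 min |

| run | time / min | [Sub] / M |
|---|---|---|
| gamma run | 1.4 | 0.4907 |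
| gamma run | 2.4 | 0.4796 |
| gamma run | 4.1 | 0.4674 |
| gamma run | 7.0 | 0.4340 |
| gamma run | 12 | 0.3815 |
| gamma run | 20 | 0.3152 |
| gamma run | 35 | 0.2108 |
| delta run | 1.4 | 0.7390 |
| delta run | 2.4 | 0.7210 |
| delta run | 4.1 | 0.6963 |
| delta run | 7.0 | 0.6577 |
| delta run | 12 | 0.5880 |
| delta run | 20 | 0.4976 |
| delta run | 35 | 0.3584 |
| beta run | 1.4 | 0.4756 |
| beta run | 2.4 | 0.4435 |
| beta run | 4.1 | 0.3929 |
| beta run | 7.0 | 0.3261 |
| beta run | 12 | 0.2199 |
| beta run | 20 | 0.1151 |
| beta run | 35 | 0.0340 |
| epsilon run | 1.4 | 0.4895 |
| epsilon run | 2.4 | 0.4805 |
| epsilon run | 4.1 | 0.4655 |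
| epsilon run | 7.0 | 0.4438 |
| epsilon run | 12 | 0.4041 |
| epsilon run | 20 | 0.3461 |
| epsilon run | 35 | 0.2565 |

(readings scatter by 0.002 M)

- Overall: Sub + Rgt -> Prd, with Cat as catalyst.
- Constant volume, constant temperature.
- Readings of a species count what is bound in complexes too.
- "The second partner" is Rgt.
- An order is taken over about fifteen percent of the charge, up and down.

* order of the initial rate in [Cat], near the charge of the gamma run, the rate being that where two percent of its Sub are Prd
* order of the initial rate in [Rgt], near the charge of the gamma run, the rate being that where two percent of its Sub are Prd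
* Sub in the eta run at 70 min, as a share of the Sub charged
* which of these the readings show (nothing beyond the main steps / the product kills the catalyst / the catalyst wakes slowly / the substrate is lost by itself / the second partner ties up the catalyst)

From 20 min to 35 min in gamma, the base-ten logarithm of Sub falls by one unit per 85.9 min. I call this D, the decade time: the minutes in which Sub falls by a factor 10 at the pace of that stretch. If D held steady, as in a pseudo-first-order decay, the reading at 35 min would put Sub in eta at 16.5% of its charge.

But the earlier stretch of gamma, 12 min to 20 min, reads 96.5 min, longer than 85.9 min. Epsilon, with twice the Rgt of gamma, reads 115 min over its last stretch, also longer than 85.9 min. More Rgt goes with a longer D, which points to Rgt tying up Cat, so D in gamma should go on shortening as its Rgt falls.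

The steady D is therefore the weak link, and I reforge it. The stretches last 8.00 min, 15.0 min and 35.0 min, roughly even steps in the logarithm of time, so I take the same step down once more. That gives D = 75.2 min and puts Sub in eta at 14.4%.

The forecast, made from the same runs, gives 0.73 for the order in Cat, −0.12 for the order in Rgt, 16.5% for eta, and "the second partner ties up the catalyst", on the ground that “Doubling Rgt slows the run, which no productive step would do, so Rgt ties up catalyst”. Its 16.5% sits with my steady-D figure, not with the reforged one.

The flask gives 0.81 for the order in Cat, 0.0075 for the order in Rgt, 14.7% for eta, and "the second partner ties up the catalyst".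

    Cat + Sub → Cat.Sub (1.026 /M/min)
    Cat.Sub + Rgt → Prd + Cat (2.244 /M/min)
    Cat + Rgt ⇌ Cat.Rgt, settled at all times (1.540 /M)

Taken from the reading of gamma at 35 min, Sub at 14.7% of its charge in eta at 70 min means D = 76.3 min over that last stretch, shorter than 85.9 min. At 70 min eta holds 14.7% of the Sub charged rather than 7.85% because of the association of Cat + Rgt to Cat.Rgt. Beta holds 3.00 times the Cat of gamma, and the D of the last stretch of gamma, divided by that ratio, gives 8.61 min for half of the Sub to turn at that pace, while Prd in beta comes to half of the Sub charged at 10.5 min.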